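Target: 3,5,3',5'-tetrahydroxy-7,8,4'-trimethoxyflavone, an achiral molecule, so no stereocentre has to be set.
Cuts: first O1–C2 of ring C (cyclodehydration in reverse), then C2–C3 and C2–C1' together.
Enabling feature: once O1 is detached, C2 is a ketone carbonyl whose only carbon neighbours are C3 (the oxygen-bearing alpha carbon of the ring A aryl ketone C4) and C1' of ring B. Such a carbon can be supplied as carbon monoxide between an enolate and an aryl iodide.
Forward: rings A and B are bought. A ring A alpha-benzyloxy ketone (four steps) and a ring B aryl iodide (three steps) are joined through CO to an open 1,3-diketone, and ring C then closes by attack of O1 on C2 with loss of water.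
Regiochemistry: the 5-oxygen stays methylated until ring C exists, so only one phenol can close and the 5,7,8-pattern is fixed. BCl3 then frees the 3-OH and the 5-OH.
The C3 centre formed in the coupling is racemic and enolisable, and it becomes sp2 on ring closure.

Key step: step 8

Remark: the acetophenone and 2-methoxyresorcinol starting materials are taken as catalogue items, and the 1,3-diketones are drawn as diketo tautomers with an undefined, configurationally labile C3.

Step 1
Reactants: 1 2'-hydroxy-3',4',6'-trimethoxyacetophenone
Product: 2 1-[3,4,6-trimethoxy-2-(methoxymethoxy)phenyl]ethan-1-one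
Conditions: NaH (1.1 equiv), MOMCl (1.2 equiv), DMF, 0 °C to rt
Reagents that add atoms: chloromethyl methyl ether (MOMCl), COCCl
Why: Williamson-type O-alkylation, in which NaH deprotonates the chelated phenol (far more acidic than the methyl ketone) and the phenoxide is trapped as a MOM acetal that tolerates every basic step up to step 8.

Step 2
Reactants: 2 1-[3,4,6-trimethoxy-2-(methoxymethoxy)phenyl]ethan-1-one
Product: 3 trimethyl({1-[3,4,6-trimethoxy-2-(methoxymethoxy)phenyl]ethenyl}oxy)silane
Conditions: LiN(SiMe3)2 (1.2 equiv), TMSCl (1.5 equiv), THF, −78 to 0 °C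
Reagents that add atoms: chlorotrimethylsilane (TMSCl), C[Si](C)(C)Cl
Why: Enolate O-silylation, where the methyl group is the only enolisable position and the basic, Lewis-acid-free conditions leave the MOM acetal untouched.

Step 3
Reactants: 3 trimethyl({1-[3,4,6-trimethoxy-2-(methoxymethoxy)phenyl]ethenyl}oxy)silane
Product: 5 2-hydroxy-1-[3,4,6-trimethoxy-2-(methoxymethoxy)phenyl]ethan-1-one, via alpha-silyloxy ketone 4 (not isolated)
Conditions: mCPBA (1.05 equiv), CH2Cl2, −20 to 0 °C; then citric acid (cat), MeOH, rt
Reagents that add atoms: 3-chloroperoxybenzoic acid (mCPBA), OOC(=O)c1cccc(Cl)c1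
Why: Rubottom oxidation, in which the peracid epoxidises the electron-rich enol ether double bond much faster than it touches the arene, a 1,4-silyl shift gives 4, and mild acid methanolysis removes the TMS group without harming the aryl MOM ether.

Step 4
Reactants: 5 2-hydroxy-1-[3,4,6-trimethoxy-2-(methoxymethoxy)phenyl]ethan-1-one
Product: 6 2-(benzyloxy)-1-[3,4,6-trimethoxy-2-(methoxymethoxy)phenyl]ethan-1-one
Conditions: BnBr (1.5 equiv), Ag2O (1.5 equiv), 4 Å MS, CH2Cl2, rt, dark
Reagents that add atoms: benzyl bromide (BnBr), BrCc1ccccc1
Why: Silver-oxide-promoted Williamson benzylation, which needs no soluble strong base, so the alpha-ketol should be O-alkylated without enediol isomerisation or C-alkylation.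

Step 5
Reactants: 7 2-methoxyresorcinol
Product: 8 2-methoxy-1,3-bis(methoxymethoxy)benzene
Conditions: NaH (2.4 equiv), MOMCl (2.4 equiv), DMF, 0 °C to rt
Reagents that add atoms: chloromethyl methyl ether (MOMCl), COCCl
Why: Double Williamson-type O-alkylation of the two equivalent phenols, giving base-stable acetals that carry no aromatic C–H bonds of their own to compete in step 6.

Step 6
Reactants: 8 2-methoxy-1,3-bis(methoxymethoxy)benzene
Product: 9 2-[4-methoxy-3,5-bis(methoxymethoxy)phenyl]-4,4,5,5-tetramethyl-1,3,2-dioxaborolane
Conditions: [Ir(OMe)(cod)]2 (1.5 mol %), dtbpy (3 mol %), B2pin2 (1.0 equiv), THF, 80 °C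
Reagents that add atoms: bis(pinacolato)diboron (B2pin2), CC1(C)OB(OC1(C)C)B1OC(C)(C)C(C)(C)O1
Why: Iridium-catalysed aromatic C–H borylation under steric control, which selects C5 because it is the only ring C–H without an ortho substituent, a position that electrophilic substitution cannot reach.

Step 7
Reactants: 9 2-[4-methoxy-3,5-bis(methoxymethoxy)phenyl]-4,4,5,5-tetramethyl-1,3,2-dioxaborolane
Product: 10 5-iodo-2-methoxy-1,3-bis(methoxymethoxy)benzene
Conditions: CuI (10 mol %), 1,10-phenanthroline (20 mol %), KI (1.5 equiv), MeOH/H2O, air, 80 °C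
Reagents that add atoms: potassium iodide, [K+].[I-]
Why: Copper-catalysed aerobic iododeboronation (Chan–Lam-type transfer of the aryl group from boron to copper, then C–I reductive elimination), which places iodine at the ipso carbon, whereas an electrophilic iodine source would attack the C–H positions ortho and para to the OMOM groups.

Step 8
Reactants: 6 2-(benzyloxy)-1-[3,4,6-trimethoxy-2-(methoxymethoxy)phenyl]ethan-1-one; 10 5-iodo-2-methoxy-1,3-bis(methoxymethoxy)benzene; 11 carbon monoxide
Product: 12 2-(benzyloxy)-1-[4-methoxy-3,5-bis(methoxymethoxy)phenyl]-3-[3,4,6-trimethoxy-2-(methoxymethoxy)phenyl]propane-1,3-dione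
Conditions: 6 (2 equiv), NaN(SiMe3)2 (2 equiv), Pd(dba)2 (5 mol %), Xantphos (6 mol %), CO (1 atm), THF, 70 °C
Reagents that add atoms: none
Why: Zerovalent palladium inserts into the C–I bond of 10, CO then inserts into the aryl–palladium bond to give an aroyl complex of divalent palladium, the sodium enolate of 6 replaces iodide on the metal, and reductive elimination joins C3 to the acyl carbon, so that C2–C1' and C2–C3 are made in one catalytic cycle. This is the palladium-catalysed carbonylative alpha-arylation of ketones, known for aryl alkyl ketones such as propiophenone with aryl iodides under Pd(dba)2, a bisphosphine and NaN(SiMe3)2; the benzyloxy group makes the alpha proton of 6 more acidic and the enolate more crowded but does not alter the reaction type. No ring closes, and the one new stereocentre (C3) has no controlling element: it forms racemic, is enolisable and is erased in step 9. Carbonylation has to come before coupling, which the substrates favour because both positions ortho to iodine in 10 carry hydrogen, so CO insertion is fast at 1 atm, while direct arylation of the crowded secondary enolate is slow and the wide bite angle of Xantphos speeds reductive elimination from the aroyl stage. C- rather than O-acylation is secured by the acidity of the C3–H of 12, which lies between two carbonyl groups: the second equivalent of enolate deprotonates 12 to a delocalised diketonate, a thermodynamic sink into which any enol ester is also drained by acyl transfer, and the ketone spent as base is recovered as 6. One equivalent of amide base per ketone leaves no free amide to intercept the aroyl complex, and the MOM, benzyl and methyl ethers are inert to base, CO and palladium.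

Step 9
Reactants: 12 2-(benzyloxy)-1-[4-methoxy-3,5-bis(methoxymethoxy)phenyl]-3-[3,4,6-trimethoxy-2-(methoxymethoxy)phenyl]propane-1,3-dione
Product: 14 3-(benzyloxy)-2-(3,5-dihydroxy-4-methoxyphenyl)-5,7,8-trimethoxy-4H-chromen-4-one, via triphenol diketone 13 (not isolated)
Conditions: HCl (1.25 M in MeOH), 60 °C
Reagents that add atoms: none
Why: Acid-catalysed acetal exchange strips the three MOM groups, and the freed 2'-OH of 13, the only phenol ortho to a carbonyl, adds to the ring B carbonyl (6-exo-trig hemiketalisation) and loses water in the classical cyclodehydration of o-hydroxyaryl 1,3-diketones, while benzyl and methyl ethers are stable to dilute methanolic HCl.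

Step 10
Reactants: 14 3-(benzyloxy)-2-(3,5-dihydroxy-4-methoxyphenyl)-5,7,8-trimethoxy-4H-chromen-4-one
Product: 15 3,5-dihydroxy-2-(3,5-dihydroxy-4-methoxyphenyl)-7,8-dimethoxy-4H-chromen-4-one
Conditions: BCl3 (6 equiv), C6HMe5 (3 equiv), CH2Cl2, −78 to 0 °C; then H2O
Reagents that add atoms: none
Why: Chelation-directed Lewis-acid ether cleavage, in which BCl3 held at the C4 carbonyl oxygen activates only the two flanking ethers (the 3-O-benzyl group at −78 °C with pentamethylbenzene trapping the benzyl cation, the peri 5-O-methyl group on warming to 0 °C), whereas the unchelated 7-, 8- and 4'-methoxy groups need higher temperature and longer time.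

Compound list
1 | 2'-hydroxy-3',4',6'-trimethoxyacetophenone | CC(=O)c1c(O)c(OC)c(OC)cc1OC | starting material
2 | 1-[3,4,6-trimethoxy-2-(methoxymethoxy)phenyl]ethan-1-one | COCOc1c(OC)c(OC)cc(OC)c1C(C)=O | intermediate
3 | trimethyl({1-[3,4,6-trimethoxy-2-(methoxymethoxy)phenyl]ethenyl}oxy)silane | COCOc1c(OC)c(OC)cc(OC)c1C(=C)O[Si](C)(C)C | intermediate
4 | 1-[3,4,6-trimethoxy-2-(methoxymethoxy)phenyl]-2-[(trimethylsilyl)oxy]ethan-1-one (not isolated) | COCOc1c(OC)c(OC)cc(OC)c1C(=O)CO[Si](C)(C)C | intermediate
5 | 2-hydroxy-1-[3,4,6-trimethoxy-2-(methoxymethoxy)phenyl]ethan-1-one | COCOc1c(OC)c(OC)cc(OC)c1C(=O)CO | intermediate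
6 | 2-(benzyloxy)-1-[3,4,6-trimethoxy-2-(methoxymethoxy)phenyl]ethan-1-one | COCOc1c(OC)c(OC)cc(OC)c1C(=O)COCc1ccccc1 | intermediate
7 | 2-methoxyresorcinol | COc1c(O)cccc1O | starting material
8 | 2-methoxy-1,3-bis(methoxymethoxy)benzene | COCOc1cccc(OCOC)c1OC | intermediate
9 | 2-[4-methoxy-3,5-bis(methoxymethoxy)phenyl]-4,4,5,5-tetramethyl-1,3,2-dioxaborolane | COCOc1cc(B2OC(C)(C)C(C)(C)O2)cc(OCOC)c1OC | intermediate
10 | 5-iodo-2-methoxy-1,3-bis(methoxymethoxy)benzene | COCOc1cc(I)cc(OCOC)c1OC | intermediate
11 | carbon monoxide | [C-]#[O+] | starting material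
12 | 2-(benzyloxy)-1-[4-methoxy-3,5-bis(methoxymethoxy)phenyl]-3-[3,4,6-trimethoxy-2-(methoxymethoxy)phenyl]propane-1,3-dione (racemic, enolisable C2 of the chain) | COCOc1c(OC)c(OC)cc(OC)c1C(=O)C(OCc1ccccc1)C(=O)c1cc(OCOC)c(OC)c(OCOC)c1 | intermediate
13 | 2-(benzyloxy)-1-(3,5-dihydroxy-4-methoxyphenyl)-3-(2-hydroxy-3,4,6-trimethoxyphenyl)propane-1,3-dione (not isolated) | COc1cc(OC)c(C(=O)C(OCc2ccccc2)C(=O)c2cc(O)c(OC)c(O)c2)c(O)c1OC | intermediate
14 | 3-(benzyloxy)-2-(3,5-dihydroxy-4-methoxyphenyl)-5,7,8-trimethoxy-4H-chromen-4-one | COc1cc(OC)c2c(=O)c(OCc3ccccc3)c(-c3cc(O)c(OC)c(O)c3)oc2c1OC | intermediate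
15 | 3,5-dihydroxy-2-(3,5-dihydroxy-4-methoxyphenyl)-7,8-dimethoxy-4H-chromen-4-one | COc1cc(O)c2c(=O)c(O)c(-c3cc(O)c(OC)c(O)c3)oc2c1OC | target

Total step count: 10. Longest linear sequence: 7 (steps 1 to 4, then 8 to 10).

Steps most likely to fail

Step 8. The crowded, di-ortho-substituted enolate may capture the aroyl palladium species too slowly. Direct arylation, kinetic O-acylation or thermal breakdown of the enolate by a 1,2-shift of the benzyl group could then take over. The fallback separates the two bond formations and keeps CO as the source of C2. It sets out from 10 and 11. A palladium-catalysed aryloxycarbonylation (Pd(OAc)2, Xantphos, pentafluorophenol, Et3N, CO 1 atm, toluene, 80 °C) should give pentafluorophenyl 4-methoxy-3,5-bis(methoxymethoxy)benzoate F1, so that only C2–C1' is made on the metal. The lithium enolate of 6 (LiN(SiMe3)2, 2.2 equiv, THF, −78 °C) is then C-acylated with the active ester in a crossed Claisen condensation at −78 to 0 °C. There the enolate never meets palladium or heat. The route is rejoined at 12.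

Step 10. Demethylation may go too far at the crowded 4'- and 8-methoxy groups, helped by aryloxyboron groups formed on the neighbouring ring B phenols. Ring benzylation may also occur if cation trapping is incomplete. The fallback uses two orthogonal operations and sets out from 14. Hydrogenolysis (H2, Pd/C, EtOAc/MeOH, rt) removes only the benzyl group and should give 3-hydroxy-2-(3,5-dihydroxy-4-methoxyphenyl)-5,7,8-trimethoxy-4H-chromen-4-one F2. MgI2·OEt2 (3 equiv, THF/toluene, 70 °C) then cleaves the peri 5-O-methyl group by iodide attack on the methyl carbon within a magnesium chelate to the C4 carbonyl. This weak Lewis acid should not activate methoxy groups that lack such a chelate. The route is rejoined at 15.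

Step 4. The alpha-ketol may tautomerise through its enediol, be oxidised by the silver salt, or alkylate sluggishly. The fallback benzylates while the carbonyl is masked. It sets out from 2 and bypasses 3 to 5. Hypervalent-iodine alpha-hydroxylation in basic methanol (PhI(OAc)2, KOH, MeOH, 0 °C to rt) should give 2,2-dimethoxy-2-[3,4,6-trimethoxy-2-(methoxymethoxy)phenyl]ethan-1-ol F3. An ordinary Williamson benzylation of this primary alcohol (NaH, BnBr, THF, 0 °C to rt) should give 2-[2-(benzyloxy)-1,1-dimethoxyethyl]-1,4,5-trimethoxy-3-(methoxymethoxy)benzene F4. PPTS in wet acetone at rt then hydrolyses the strained, electron-rich aryl ketal faster than the aryl MOM ether. The route is rejoined at 6.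

Further compounds
F1 | step 8 | pentafluorophenyl 4-methoxy-3,5-bis(methoxymethoxy)benzoate | COCOc1cc(C(=O)Oc2c(F)c(F)c(F)c(F)c2F)cc(OCOC)c1OC
F2 | step 10 | 3-hydroxy-2-(3,5-dihydroxy-4-methoxyphenyl)-5,7,8-trimethoxy-4H-chromen-4-one | COc1cc(OC)c2c(=O)c(O)c(-c3cc(O)c(OC)c(O)c3)oc2c1OC
F3 | step 4 | 2,2-dimethoxy-2-[3,4,6-trimethoxy-2-(methoxymethoxy)phenyl]ethan-1-ol | COCOc1c(OC)c(OC)cc(OC)c1C(OC)(OC)CO
F4 | step 4 | 2-[2-(benzyloxy)-1,1-dimethoxyethyl]-1,4,5-trimethoxy-3-(methoxymethoxy)benzene | COCOc1c(OC)c(OC)cc(OC)c1C(OC)(OC)COCc1ccccc1
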